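**Retrosynthetic overview**

1. Locants follow abscisic acid: ring C1' (carbinol), C2'=C3', C4' (ketone), C5', C6' (quaternary); C7' and C9' are the methyls, C8' is the acyloxymethyl carbon, the side chain runs from C1 (CO2H) to C5 (on C1'). Late disconnections: dioxolane hydrolysis, Stille bond C3–C4 (vinylstannane 25 + (Z)-iodo acid 27), ester bond at the 8'-oxygen (half-ester 23 from (R)-mevalonolactone), alkyne C4≡C5 from lactol 15.
2. The core is the cis-fused bicyclic lactone 13: C5 and C8', which sit cis on the neighbours C1' and C6' in the target, are tied into a γ-lactone ring.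
3. Key disconnection: the carbocycle of 13 is cut at C3'–C4' and C2'–C1' into the monocyclic keto-lactone aldehyde 8 and 2-nitropropene 10 (a propyne equivalent of reversed polarity). Forward: carbene-catalysed Stetter addition, intramolecular nitro-aldol closure, loss of HNO2.
4. Enabling feature: the γ-hydroxy enone C4'(=O)–C3'H=C2'(CH3)–C1'(OH) of the six-membered ring (ketone and carbinol 1,4 across the alkene) next to quaternary C6'. The lactone tether turns C1' into a non-enolisable, activated α-keto-lactone carbonyl and allows only cis ring fusion.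
5. Ring order: γ-lactone ring first (step 1), C6' set on it by a chirality-transferring Claisen rearrangement (step 3), carbocycle second (step 6), lactone ring opened again (steps 8 and 9). C4' stays a dioxolane while the 8'-hydroxyl is free, so the oxygen cannot add to C2'.

Key step: step 6

Assumption: the target is taken as drawn, which by the priority rules is (1'R,6'S) in the ring (C8' cis to the side chain, hydroxyl cis to C9') and (3R) in the hydroxymethylglutarate unit.

**Route**

Step 1
Reactants: 1 diethyl 2-methyl-3-oxobutanedioate (diethyl oxalpropionate); 2 formaldehyde (37% aqueous)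
Product: 4 enol lactone 3-hydroxy-4-methylfuran-2(5H)-one, via ethyl 3-methyl-4,5-dioxooxolane-3-carboxylate 3 (not isolated)
Conditions: aq. CH2O, K2CO3 (cat.), H2O, 0 °C to rt; then 10% aq. H2SO4, 100 °C
Reagents that add atoms: none
Why: Base-catalysed aldol addition of the doubly activated carbon of 1 to formaldehyde and lactonisation onto the oxalyl ester give 3, and aqueous acid then hydrolyses and decarboxylates the β-keto ester to the enolised α-keto lactone (the classical route to sotolon-type furanones); no stereocentre is formed.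

Step 2
Reactants: 4 3-hydroxy-4-methylfuran-2(5H)-one; 5 (2S)-but-3-en-2-ol
Product: 6 3-{[(2R)-but-3-en-2-yl]oxy}-4-methylfuran-2(5H)-one
Conditions: PPh3, DIAD, THF, 0 °C to rt
Reagents that add atoms: none
Why: Mitsunobu etherification, in which the acidic enol hydroxyl is O-alkylated by the activated secondary allylic alcohol in an SN2 step with inversion, so that (S)-5 should give the (R)-ether.

Step 3
Reactants: 6 3-{[(2R)-but-3-en-2-yl]oxy}-4-methylfuran-2(5H)-one
Product: 7 (4S)-4-[(2E)-but-2-en-1-yl]-4-methyloxolane-2,3-dione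
Conditions: Ho(fod)3 [tris(6,6,7,7,8,8,8-heptafluoro-2,2-dimethyloctane-3,5-dionato)holmium] (10 mol %), CHCl3, 60 °C
Reagents that add atoms: none
Why: Lewis-acid-catalysed Claisen rearrangement of the allyl enol ether of a cyclic 1,2-dicarbonyl compound; the suprafacial [3,3] shift through a chair transition state with the butenyl methyl equatorial (an axial methyl would clash with the lactone carbonyl) should transfer the ether stereocentre to C6' as (S) and give the (E)-alkene.

Step 4
Reactants: 7 (4S)-4-[(2E)-but-2-en-1-yl]-4-methyloxolane-2,3-dione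
Product: 8 (4S)-4-methyl-4-(2-oxoethyl)oxolane-2,3-dione
Conditions: O3, CH2Cl2, −78 °C; then Me2S, −78 °C to rt; used at once under anhydrous conditions
Reagents that add atoms: ozone [O-][O+]=O
Why: Ozonolysis with reductive work-up cuts the propenyl group down to the aldehyde carbon C4'; the quaternary centre cannot epimerise and the α-keto lactone has no enolisable hydrogen.

Step 5
Reactants: 9 2-nitropropan-1-ol
Product: 10 2-nitroprop-1-ene
Conditions: phthalic anhydride, 150–180 °C, reduced pressure, product distilled into a cold receiver and used fresh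
Reagents that add atoms: none
Why: Dehydration of a β-nitro alcohol through its hydrogen phthalate with elimination, the volatile nitroalkene being removed as it forms (a standard preparative procedure).

Step 6
Reactants: 8 (4S)-4-methyl-4-(2-oxoethyl)oxolane-2,3-dione; 10 2-nitroprop-1-ene
Product: 13 (3aS,7aR)-7a-hydroxy-3a,7-dimethyl-3a,4-dihydro-2-benzofuran-1,5(3H,7aH)-dione, via Stetter adduct 11 (not isolated), via nitro aldol 12 (not isolated)
Conditions: 6,7-dihydro-2-(pentafluorophenyl)-5H-pyrrolo[2,1-c][1,2,4]triazol-2-ium tetrafluoroborate (20 mol %), K2CO3 (1.5 equiv), 4 Å MS, THF (0.05 M), 0 °C to rt, 10 (2 equiv) added slowly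
Reagents that add atoms: none
Why: Proposed new method: the carbene from the triazolium salt turns the aldehyde carbon C4' of 8 into an acyl anion equivalent (Breslow intermediate) that adds to the unsubstituted alkene carbon of 10 (Stetter reaction, bond C3'–C4'); the nitronate so formed at C2' lies next to the non-enolisable, strongly electrophilic keto-lactone carbonyl C1' and closes the carbocycle by a 6-exo-trig nitro-aldol (Henry) addition (bond C2'–C1'), after which carbonate-mediated E1cB loss of nitrite from the β-nitro ketone 12 gives the enone, so that 10 serves as a propyne equivalent. The closest known reaction types are the carbene-catalysed Stetter reaction of aliphatic aldehydes with nitroalkenes, domino Stetter–aldol sequences and Michael–Henry cyclisations onto α-keto esters; their union with the nitrite elimination into one alkyne-type [4+2] annulation is what is new. The only new stereocentre that survives is C1': the nitronate carbon is delivered from the C5' arm on C6', and a γ-lactone can carry the new six-membered ring only cis-fused, so the hydroxyl should end up cis to the C6' methyl and C5 cis to C8', as in the target, while the nitro-bearing centre C2' is lost in the elimination. The step needs the Breslow intermediate to choose the nitroalkene over benzoin-type addition to the keto-lactone carbonyl, which the irreversible Stetter step, the reversibility of benzoin additions, the strain of the four-membered intramolecular benzoin product and the slow addition of excess 10 should secure. It also needs ring closure to outrun loss of HNO2 from the open-chain adduct 11, which the placing of the nascent nitronate beside the activated ketone should secure.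

Step 7
Reactants: 13 (3aS,7aR)-7a-hydroxy-3a,7-dimethyl-3a,4-dihydro-2-benzofuran-1,5(3H,7aH)-dione
Product: 14 (3aS,7aR)-7a-hydroxy-3a,7-dimethyl-3a,4-dihydro-3H-spiro[2-benzofuran-5,2'-[1,3]dioxolan]-1(7aH)-one
Conditions: TMSOCH2CH2OTMS, TMSOTf (5 mol %), CH2Cl2, −78 to −20 °C; pyridine quench
Reagents that add atoms: 1,2-bis(trimethylsilyloxy)ethane C[Si](C)(C)OCCO[Si](C)(C)C
Why: Ketalisation with the bis-silyl ether under TMSOTf catalysis converts the enone carbonyl into the dioxolane at low temperature without moving the double bond (C1' is quaternary, so no endocyclic shift is possible) and leaves the lactone untouched.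

Step 8
Reactants: 14 dioxolane lactone
Product: 15 (3aS,7aR)-3a,7-dimethyl-3a,4-dihydro-1H,3H-spiro[2-benzofuran-5,2'-[1,3]dioxolane]-1,7a-diol (lactol; both anomers)
Conditions: i-Bu2AlH (2.5 equiv), CH2Cl2, −78 °C; aq. potassium sodium tartrate work-up
Reagents that add atoms: none
Why: Half-reduction of the lactone to the lactol at −78 °C, where the tetrahedral aluminium alkoxide (held by the neighbouring C1' alkoxide) should survive until work-up; the ketal and the alkene are inert.

Step 9
Reactants: 15 lactol; 16 dimethyl (1-diazo-2-oxopropyl)phosphonate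
Product: 17 (8R,9S)-8-ethynyl-9-(hydroxymethyl)-7,9-dimethyl-1,4-dioxaspiro[4.5]dec-6-en-8-ol
Conditions: K2CO3, MeOH, 0 °C to rt
Reagents that add atoms: none
Why: Seyferth–Gilbert homologation with the Ohira–Bestmann reagent on the open hydroxy-aldehyde form of the lactol gives the terminal alkyne (C4) and frees the 8'-hydroxyl; C1' bears no hydrogen and cannot epimerise.

Step 10
Reactants: 18 (R)-mevalonolactone [(4R)-4-hydroxy-4-methyloxan-2-one]
Product: 20 benzyl (3R)-3,5-dihydroxy-3-methylpentanoate, via potassium (R)-mevalonate 19 (not isolated)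
Conditions: KOH (1.0 equiv), H2O, rt, evaporate; then BnBr, DMF, rt
Reagents that add atoms: potassium hydroxide [K+].[OH-]; benzyl bromide BrCc1ccccc1
Why: Saponification of the δ-lactone and SN2 O-benzylation of the carboxylate under neutral conditions that avoid relactonisation; the stereocentre is not touched.

Step 11
Reactants: 20 benzyl (3R)-3,5-dihydroxy-3-methylpentanoate
Product: 21 (3R)-5-(benzyloxy)-3-hydroxy-3-methyl-5-oxopentanoic acid
Conditions: TEMPO (cat.), PhI(OAc)2 (2.2 equiv), MeCN/H2O, rt
Reagents that add atoms: water O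
Why: TEMPO/PhI(OAc)2 oxidation of the primary alcohol through the aldehyde hydrate to the carboxylic acid; the tertiary alcohol cannot be oxidised.

Step 12
Reactants: 21 (3R)-5-(benzyloxy)-3-hydroxy-3-methyl-5-oxopentanoic acid
Product: 22 1-benzyl 5-methyl (3R)-3-hydroxy-3-methylpentanedioate
Conditions: TMSCHN2, toluene/MeOH, 0 °C
Reagents that add atoms: (trimethylsilyl)diazomethane C[Si](C)(C)C=[N+]=[N-]
Why: Methyl ester formation from the carboxylic acid with (trimethylsilyl)diazomethane and methanol, without acid or base that could cause retro-aldol cleavage or lactonisation.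

Step 13
Reactants: 22 1-benzyl 5-methyl (3R)-3-hydroxy-3-methylpentanedioate
Product: 23 (3S)-3-hydroxy-5-methoxy-3-methyl-5-oxopentanoic acid
Conditions: H2 (1 atm), Pd/C, EtOAc, rt
Reagents that add atoms: none
Why: Hydrogenolysis of the benzyl ester frees the carboxyl group that was C1 of mevalonate, so the two acetic acid arms are told apart; the descriptor changes to (S) only through the priority rules and returns to (3R) once this carboxyl is esterified in step 14.

Step 14
Reactants: 17 alkynyl diol; 23 (3S)-3-hydroxy-5-methoxy-3-methyl-5-oxopentanoic acid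
Product: 24 [(8R,9S)-8-ethynyl-8-hydroxy-7,9-dimethyl-1,4-dioxaspiro[4.5]dec-6-en-9-yl]methyl methyl (3R)-3-hydroxy-3-methylpentanedioate
Conditions: 23 (1.5 equiv), DIC, DMAP (cat.), CH2Cl2, 0 °C to rt
Reagents that add atoms: none
Why: Steglich esterification in which only the primary (neopentyl) 8'-hydroxyl of 17 should be acylated, the tertiary alcohols of both partners being unreactive under carbodiimide/DMAP conditions.

Step 15
Reactants: 24 alkynyl ester
Product: 25 [(8R,9S)-8-hydroxy-7,9-dimethyl-8-[(E)-2-(tributylstannyl)ethenyl]-1,4-dioxaspiro[4.5]dec-6-en-9-yl]methyl methyl (3R)-3-hydroxy-3-methylpentanedioate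
Conditions: Bu3SnH, PdCl2(PPh3)2 (2 mol %), THF, 0 °C
Reagents that add atoms: tributyltin hydride CCCC[SnH](CCCC)CCCC
Why: Palladium-catalysed syn-hydrostannation of the terminal alkyne, in which the fully substituted propargylic carbon C1' should direct tin to the terminal carbon and so give the (E)-vinylstannane.

Step 16
Reactants: 26 but-2-ynoic acid
Product: 27 (2Z)-3-iodobut-2-enoic acid
Conditions: NaI, AcOH, 110 °C
Reagents that add atoms: sodium iodide [Na+].[I-]
Why: Anti-addition of HI (NaI in acetic acid) to the 2-alkynoic acid places iodine at C3 cis to the carboxyl group, which gives the (Z)-iodo acid.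

Step 17
Reactants: 25 vinylstannane; 27 (2Z)-3-iodobut-2-enoic acid
Product: 30 (2Z,4E)-5-[(8R,9S)-8-hydroxy-9-({[(3R)-3-hydroxy-5-methoxy-3-methyl-5-oxopentanoyl]oxy}methyl)-7,9-dimethyl-1,4-dioxaspiro[4.5]dec-6-en-8-yl]-3-methylpenta-2,4-dienoic acid, via tributylstannyl (2Z)-3-iodobut-2-enoate 28 (not isolated), via tributylstannyl dienoate 29 (not isolated)
Conditions: 27, (Bu3Sn)2O (0.5 equiv), Et2O, rt; then 25, PdCl2(MeCN)2 (5 mol %), DMF, rt, dark; cold 0.1 M aq. HCl work-up
Reagents that add atoms: none
Why: Stille coupling with retention of configuration at both alkenes forms the C3–C4 bond and the (2Z,4E)-diene; the carboxylic acid is masked in the flask as its tributylstannyl ester, which the acidic work-up cleaves.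

Step 18
Reactants: 30 dienoic acid dioxolane
Product: 31 (2Z,4E)-5-[(1R,6S)-1-hydroxy-6-({[(3R)-3-hydroxy-5-methoxy-3-methyl-5-oxopentanoyl]oxy}methyl)-2,6-dimethyl-4-oxocyclohex-2-en-1-yl]-3-methylpenta-2,4-dienoic acid (target)
Conditions: 1 M aq. HCl, THF, 0 °C to rt, dark
Reagents that add atoms: water O
Why: Acid-catalysed hydrolysis of the dioxolane releases the C4' enone only now, when the 8'-oxygen is acylated and cannot add to C2'; the tertiary alcohols, the esters and the dienoic acid should tolerate dilute acid.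

**Compound list**

1 | diethyl 2-methyl-3-oxobutanedioate (diethyl oxalpropionate) | CCOC(=O)C(=O)C(C)C(=O)OCC | starting material
2 | formaldehyde (37% aqueous) | C=O | starting material
3 | ethyl 3-methyl-4,5-dioxooxolane-3-carboxylate (racemic) | CCOC(=O)C1(C)COC(=O)C1=O | intermediate
4 | 3-hydroxy-4-methylfuran-2(5H)-one | CC1=C(O)C(=O)OC1 | intermediate
5 | (2S)-but-3-en-2-ol | C[C@H](O)C=C | starting material
6 | 3-{[(2R)-but-3-en-2-yl]oxy}-4-methylfuran-2(5H)-one | C[C@@H](OC1=C(C)COC1=O)C=C | intermediate
7 | (4S)-4-[(2E)-but-2-en-1-yl]-4-methyloxolane-2,3-dione | O=C1OC[C@](C)(C/C=C/C)C1=O | intermediate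
8 | (4S)-4-methyl-4-(2-oxoethyl)oxolane-2,3-dione | O=C1OC[C@](C)(CC=O)C1=O | intermediate
9 | 2-nitropropan-1-ol (racemic) | CC(CO)[N+](=O)[O-] | starting material
10 | 2-nitroprop-1-ene | CC(=C)[N+](=O)[O-] | intermediate
11 | (4S)-4-methyl-4-(4-nitro-2-oxopentyl)oxolane-2,3-dione (Stetter adduct, both epimers at the nitro carbon) | O=C1OC[C@](C)(CC(=O)CC(C)[N+](=O)[O-])C1=O | intermediate
12 | (3aS,7aS)-7a-hydroxy-3a,7-dimethyl-7-nitrohexahydro-2-benzofuran-1,5-dione (cis-fused nitro aldol, both epimers at C7) | O=C2OC[C@]1(C)CC(=O)CC(C)([N+](=O)[O-])[C@@]12O | intermediate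
13 | (3aS,7aR)-7a-hydroxy-3a,7-dimethyl-3a,4-dihydro-2-benzofuran-1,5(3H,7aH)-dione | O=C2OC[C@]1(C)CC(=O)C=C(C)[C@@]12O | intermediate
14 | (3aS,7aR)-7a-hydroxy-3a,7-dimethyl-3a,4-dihydro-3H-spiro[2-benzofuran-5,2'-[1,3]dioxolan]-1(7aH)-one | O=C2OC[C@]1(C)CC3(OCCO3)C=C(C)[C@@]12O | intermediate
15 | (3aS,7aR)-3a,7-dimethyl-3a,4-dihydro-1H,3H-spiro[2-benzofuran-5,2'-[1,3]dioxolane]-1,7a-diol (lactol, both anomers) | OC2OC[C@]1(C)CC3(OCCO3)C=C(C)[C@@]12O | intermediate
16 | dimethyl (1-diazo-2-oxopropyl)phosphonate | CC(=O)C(=[N+]=[N-])P(=O)(OC)OC | starting material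
17 | (8R,9S)-8-ethynyl-9-(hydroxymethyl)-7,9-dimethyl-1,4-dioxaspiro[4.5]dec-6-en-8-ol | OC[C@]1(C)CC2(OCCO2)C=C(C)[C@]1(O)C#C | intermediate
18 | (R)-mevalonolactone, (4R)-4-hydroxy-4-methyloxan-2-one | C[C@]1(O)CC(=O)OCC1 | starting material
19 | potassium (3R)-3,5-dihydroxy-3-methylpentanoate | OCC[C@@](C)(O)CC(=O)[O-].[K+] | intermediate
20 | benzyl (3R)-3,5-dihydroxy-3-methylpentanoate | OCC[C@@](C)(O)CC(=O)OCc1ccccc1 | intermediate
21 | (3R)-5-(benzyloxy)-3-hydroxy-3-methyl-5-oxopentanoic acid | OC(=O)C[C@@](C)(O)CC(=O)OCc1ccccc1 | intermediate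
22 | 1-benzyl 5-methyl (3R)-3-hydroxy-3-methylpentanedioate | COC(=O)C[C@@](C)(O)CC(=O)OCc1ccccc1 | intermediate
23 | (3S)-3-hydroxy-5-methoxy-3-methyl-5-oxopentanoic acid | COC(=O)C[C@@](C)(O)CC(=O)O | intermediate
24 | [(8R,9S)-8-ethynyl-8-hydroxy-7,9-dimethyl-1,4-dioxaspiro[4.5]dec-6-en-9-yl]methyl methyl (3R)-3-hydroxy-3-methylpentanedioate | COC(=O)C[C@@](C)(O)CC(=O)OC[C@]1(C)CC2(OCCO2)C=C(C)[C@]1(O)C#C | intermediate
25 | [(8R,9S)-8-hydroxy-7,9-dimethyl-8-[(E)-2-(tributylstannyl)ethenyl]-1,4-dioxaspiro[4.5]dec-6-en-9-yl]methyl methyl (3R)-3-hydroxy-3-methylpentanedioate | COC(=O)C[C@@](C)(O)CC(=O)OC[C@]1(C)CC2(OCCO2)C=C(C)[C@]1(O)/C=C/[Sn](CCCC)(CCCC)CCCC | intermediate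
26 | but-2-ynoic acid | CC#CC(=O)O | starting material
27 | (2Z)-3-iodobut-2-enoic acid | C/C(I)=C/C(=O)O | intermediate
28 | tributylstannyl (2Z)-3-iodobut-2-enoate | C/C(I)=C/C(=O)O[Sn](CCCC)(CCCC)CCCC | intermediate
29 | tributylstannyl ester of 30 | COC(=O)C[C@@](C)(O)CC(=O)OC[C@]1(C)CC2(OCCO2)C=C(C)[C@]1(O)/C=C/C(C)=C\C(=O)O[Sn](CCCC)(CCCC)CCCC | intermediate
30 | (2Z,4E)-5-[(8R,9S)-8-hydroxy-9-({[(3R)-3-hydroxy-5-methoxy-3-methyl-5-oxopentanoyl]oxy}methyl)-7,9-dimethyl-1,4-dioxaspiro[4.5]dec-6-en-8-yl]-3-methylpenta-2,4-dienoic acid | COC(=O)C[C@@](C)(O)CC(=O)OC[C@]1(C)CC2(OCCO2)C=C(C)[C@]1(O)/C=C/C(C)=C\C(=O)O | intermediate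
31 | (2Z,4E)-5-[(1R,6S)-1-hydroxy-6-({[(3R)-3-hydroxy-5-methoxy-3-methyl-5-oxopentanoyl]oxy}methyl)-2,6-dimethyl-4-oxocyclohex-2-en-1-yl]-3-methylpenta-2,4-dienoic acid | COC(=O)C[C@@](C)(O)CC(=O)OC[C@]1(C)CC(=O)C=C(C)[C@]1(O)/C=C/C(C)=C\C(=O)O | target

**Step count and risks**

Total steps: 18. Longest linear sequence: 12 steps (steps 1–4, 6–9, 14, 15, 17, 18).

Steps most likely to fail:

1. Step 6 (proposed method). The carbene–aldehyde adduct may be diverted into benzoin-type addition to, or hydride transfer onto, the keto-lactone carbonyl. The nitroalkene may polymerise under base. The open-chain adduct may lose HNO2 before the ring closes. The fallback uses known reaction types only, makes the two bonds in separate steps, sets out from 8 and comes back at 13. Pinnick oxidation of 8 (NaClO2, NaH2PO4, 2-methylbut-2-ene, t-BuOH/H2O) should give 2-[(3S)-3-methyl-4,5-dioxooxolan-3-yl]acetic acid F1. Oxalyl chloride with catalytic DMF should give 2-[(3S)-3-methyl-4,5-dioxooxolan-3-yl]acetyl chloride F2. AlCl3-mediated acylation of 1-(trimethylsilyl)propyne at the silicon-bearing carbon (CH2Cl2, 0 °C) should give the ynone (4S)-4-methyl-4-(2-oxopent-3-yn-1-yl)oxolane-2,3-dione F3. Anti-hydroiodination with NaI in acetic acid should give the β-iodo enone (4S)-4-[(3Z)-4-iodo-2-oxopent-3-en-1-yl]-4-methyloxolane-2,3-dione F4. An intramolecular Nozaki–Hiyama–Kishi reaction (CrCl2, catalytic NiCl2, DMF, rt) should then add the alkenylchromium carbon C2' to the keto-lactone carbonyl C1' from the tethered face and give 13.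

2. Step 3. Chirality transfer may be incomplete, through a competing boat transition state or through Lewis-acid ionisation and recombination of the secondary allylic ether, which would erode the enantiopurity at C6'. The fallback replaces substrate control by catalyst control, sets out from 4 and comes back at 8. O-Allylation of 4 (allyl bromide, K2CO3, DMF, 0 °C) should give 4-methyl-3-(prop-2-en-1-yloxy)furan-2(5H)-one F5. A catalytic enantioselective Claisen rearrangement of this 2-alkoxycarbonyl allyl vinyl ether with the chelating divalent-copper Lewis acid [Cu((S,S)-t-Bu-box)(H2O)2](SbF6)2 (CH2Cl2, rt; the ligand antipode to be fixed by a test run) should give (4S)-4-methyl-4-(prop-2-en-1-yl)oxolane-2,3-dione F6. Ozonolysis (O3, then Me2S) leads to 8.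

3. Step 9. The hindered lactol may not open, or the α-hydroxy aldehyde may undergo base-induced α-ketol rearrangement before homologation. The fallback avoids base, diazo and tin chemistry, sets out from 15 and comes back at 30. Takai-type olefination of the lactol with Cl2CHB(pin), CrCl2 and LiI in THF should give (8R,9S)-9-(hydroxymethyl)-7,9-dimethyl-8-[(E)-2-(4,4,5,5-tetramethyl-1,3,2-dioxaborolan-2-yl)ethenyl]-1,4-dioxaspiro[4.5]dec-6-en-8-ol F7. Steglich esterification with 23 (DIC, catalytic DMAP) should give the corresponding 8'-O-(3-hydroxy-3-methylglutarate methyl ester) boronate F8. Suzuki–Miyaura coupling of this ester with 27 (Pd(PPh3)4, aq. K3PO4, THF, dark) should proceed with retention at both alkenes to 30.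

**Further compounds**

F1 | step 6 | 2-[(3S)-3-methyl-4,5-dioxooxolan-3-yl]acetic acid | O=C1OC[C@](C)(CC(=O)O)C1=O
F2 | step 6 | 2-[(3S)-3-methyl-4,5-dioxooxolan-3-yl]acetyl chloride | O=C1OC[C@](C)(CC(=O)Cl)C1=O
F3 | step 6 | (4S)-4-methyl-4-(2-oxopent-3-yn-1-yl)oxolane-2,3-dione | O=C1OC[C@](C)(CC(=O)C#CC)C1=O
F4 | step 6 | (4S)-4-[(3Z)-4-iodo-2-oxopent-3-en-1-yl]-4-methyloxolane-2,3-dione | O=C1OC[C@](C)(CC(=O)/C=C(/C)I)C1=O
F5 | step 3 | 4-methyl-3-(prop-2-en-1-yloxy)furan-2(5H)-one | C=CCOC1=C(C)COC1=O
F6 | step 3 | (4S)-4-methyl-4-(prop-2-en-1-yl)oxolane-2,3-dione | O=C1OC[C@](C)(CC=C)C1=O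
F7 | step 9 | (8R,9S)-9-(hydroxymethyl)-7,9-dimethyl-8-[(E)-2-(4,4,5,5-tetramethyl-1,3,2-dioxaborolan-2-yl)ethenyl]-1,4-dioxaspiro[4.5]dec-6-en-8-ol | OC[C@]1(C)CC2(OCCO2)C=C(C)[C@]1(O)/C=C/B3OC(C)(C)C(C)(C)O3
F8 | step 9 | [(8R,9S)-8-hydroxy-7,9-dimethyl-8-[(E)-2-(4,4,5,5-tetramethyl-1,3,2-dioxaborolan-2-yl)ethenyl]-1,4-dioxaspiro[4.5]dec-6-en-9-yl]methyl methyl (3R)-3-hydroxy-3-methylpentanedioate | COC(=O)C[C@@](C)(O)CC(=O)OC[C@]1(C)CC2(OCCO2)C=C(C)[C@]1(O)/C=C/B3OC(C)(C)C(C)(C)O3
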